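**Strategy.** The route rests on cutting the phloroglucinol A ring away from the C ring at C4a–C5 and C8–C8a. The A ring carries oxygen on C5, C7 and (as ring O1) C8a, a 1,3,5-pattern that a 1,1,3-trioxygenated butadiene delivers to the C4-carbonyl-polarised enone of a pyranone. The precursor is therefore the complete C ring, a (2S)-2-aryl-2,3-dihydro-4H-pyran-4-one with the geranyl ether in place and a phenylsulfinyl group on the future C4a. In one operation a Diels–Alder addition, thermal loss of PhSOH and mild hydrolysis should build the aromatic 5,7-diol and give the target directly. C2 is set earlier by a catalytic asymmetric aldol–cyclisation.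

Key step: step 8

Assumption: (S)-BINOL is taken to direct the silyl dienol ether to the Si face of the aryl aldehyde, as BINOL–titanium catalysts do in allylations and aldol additions of aldehydes; the configuration would be checked at the sulfide pyranone and (R)-BINOL used if the sense were opposite.

Remark: the sulfoxide precursor is carried as both configurations at sulfur, which is of no consequence because sulfur leaves in the key step.

**Step 1**
Reactants: 1 4-hydroxybenzaldehyde; 2 geranyl bromide [(2E)-1-bromo-3,7-dimethylocta-2,6-diene]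
Product: 3 4-{[(2E)-3,7-dimethylocta-2,6-dien-1-yl]oxy}benzaldehyde (4-geranyloxybenzaldehyde)
Conditions: K2CO3, acetone, reflux
Reagents that add atoms: none
Why: Williamson ether synthesis, in which the phenoxide displaces the primary allylic bromide by SN2 with the 2E geometry retained and the aldehyde inert to carbonate.

**Step 2**
Reactants: 4 (E)-4-methoxybut-3-en-2-one; 5 thiophenol
Product: 8 4-methoxy-3-(phenylsulfanyl)but-3-en-2-one (E/Z not controlled), via benzenesulfenyl chloride 6 (not isolated), via chloro sulfide adduct 7 (not isolated)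
Conditions: 5, NCS, CH2Cl2, 0 °C; then 4, −78 → 0 °C; then Et3N, 0 °C → rt
Reagents that add atoms: none
Why: S-chlorination of the thiol gives the sulfenyl chloride, which should add to the enol ether C=C with sulfur at the nucleophilic C3 and chloride at the oxygen-stabilised C4, after which triethylamine removes HCl (addition–elimination α-sulfenylation of a β-alkoxy enone).

**Step 3**
Reactants: 8 4-methoxy-3-(phenylsulfanyl)but-3-en-2-one
Product: 9 1-methoxy-2-(phenylsulfanyl)-3-(trimethylsilyloxy)buta-1,3-diene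
Conditions: TMSOTf, Et3N, Et2O, 0 °C; used crude under argon
Reagents that add atoms: trimethylsilyl trifluoromethanesulfonate, C[Si](C)(C)OS(=O)(=O)C(F)(F)F
Why: Soft enolisation and O-silylation of the methyl ketone, the only enolisable position, should give the 2-substituted 1-alkoxy-3-silyloxy diene (silyl enol ether formation).

**Step 4**
Reactants: 3 4-geranyloxybenzaldehyde; 9 1-methoxy-2-(phenylsulfanyl)-3-(trimethylsilyloxy)buta-1,3-diene
Product: 11 (2S)-2-(4-{[(2E)-3,7-dimethylocta-2,6-dien-1-yl]oxy}phenyl)-5-(phenylsulfanyl)-2,3-dihydro-4H-pyran-4-one, via silyl aldol adduct 10 (not isolated)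
Conditions: (S)-BINOL (20 mol%), Ti(OiPr)4 (10 mol%), 4 Å MS, Et2O, −20 °C; then TFA (0.2 equiv), CH2Cl2, 0 °C, short contact, NaHCO3 quench
Reagents that add atoms: none
Why: A catalytic asymmetric Mukaiyama aldol addition of the silyl dienol ether to the titanium–BINOLate-bound aldehyde sets C2 under ligand control (Si face), and acid then closes the ring by 6-endo oxa-Michael addition and loss of methanol with the C2–O bond untouched, which amounts to a formal hetero-Diels–Alder reaction of a 1-alkoxy-3-silyloxy diene.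

**Step 5**
Reactants: 11 (2S)-5-(phenylsulfanyl) pyranone
Product: 12 (2S)-2-(4-{[(2E)-3,7-dimethylocta-2,6-dien-1-yl]oxy}phenyl)-5-(phenylsulfinyl)-2,3-dihydro-4H-pyran-4-one (both configurations at sulfur)
Conditions: NaIO4 (1.1 equiv), MeOH/THF/H2O, 0 °C → rt
Reagents that add atoms: sodium periodate, [Na+].[O-]I(=O)(=O)=O
Why: Periodate oxidation of a sulfide to the sulfoxide is expected to stop at that level and to leave the trisubstituted alkenes, the enol ether and C2 untouched under neutral conditions.

**Step 6**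
Reactants: 13 methyl acetoacetate
Product: 14 methyl 3-(trimethylsilyloxy)but-2-enoate
Conditions: TMSCl, Et3N, hexane, rt
Reagents that add atoms: chlorotrimethylsilane, C[Si](C)(C)Cl
Why: O-silylation of the enol of the β-keto ester (silyl enol ether formation).

**Step 7**
Reactants: 14 methyl 3-(trimethylsilyloxy)but-2-enoate
Product: 16 1-methoxy-1,3-bis(trimethylsilyloxy)buta-1,3-diene, via lithium dienolate 15 (not isolated)
Conditions: LDA, THF, −78 °C; then TMSCl, −78 °C → rt; distilled, used fresh
Reagents that add atoms: chlorotrimethylsilane, C[Si](C)(C)Cl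
Why: γ-Deprotonation of the vinylogous ester gives the dienolate, which is silylated on the ester oxygen to the silyl ketene acetal (O-silylation of an ester dienolate).

**Step 8**
Reactants: 12 (2S)-5-(phenylsulfinyl) pyranone; 16 1-methoxy-1,3-bis(trimethylsilyloxy)buta-1,3-diene
Product: 19 (2S)-5,7-dihydroxy-2-(4-{[(2E)-3,7-dimethylocta-2,6-dien-1-yl]oxy}phenyl)-2,3-dihydro-4H-chromen-4-one [(S)-4'-O-geranylnaringenin], via sulfinyl cycloadduct 17 (not isolated), via dienyl silyl ketal 18 (not isolated)
Conditions: 16 (3 equiv), toluene, rt → 70 °C, argon; then THF/0.5 M aq. HCl, 0 °C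
Reagents that add atoms: none
Why: Proposed new method: a thermal normal-demand Diels–Alder reaction is expected in which the CH2 terminus of 16 (largest HOMO coefficient) bonds first to the oxygen-bearing β-carbon of the sulfinyl enone (making C8–C8a) and the ketene-acetal carbon then bonds to the sulfinyl-bearing α-carbon (making C4a–C5), so that the six-membered A ring is closed by an intermolecular [4+2] annulation to give cis-fused 17. Because the addition is suprafacial, the sulfinyl group on C4a and the hydrogen on C8a are cis, and this β-keto sulfoxide should lose benzenesulfenic acid by syn-elimination on gentle heating to give the C4a=C8a bond of 18 without an enolate or oxocarbenium ion that could expel O1 or open the C ring. Dilute acid then cleaves the silyl methyl ketal at C5 and the silyl enol ether at C7, and the resulting cyclohexadienone tautomerises to the 5,7-dihydroxy arene. The closest known reaction type is the Diels–Alder/sulfoxide-elimination benzannulation of 3-sulfinylchromones and 2-sulfinyl enones with 1-alkoxy-3-silyloxy dienes, together with the annulation of haloquinones by 1,1,3-trioxygenated dienes; it has not been shown on a 2,3-dihydro-4H-pyran-4-one. No new stereocentre survives (C4a, C8a and C5 of 17 all become sp2), and C2 is remote and sees only neutral or weakly acidic conditions. The step needs regioselectivity, which the concordant polarisation of the dienophile by the C4 carbonyl and the sulfinyl group should secure, and chemoselectivity for the activated C=C over the two unactivated geranyl alkenes, which the electron-rich diene should secure.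

**Compound list**

1 | 4-hydroxybenzaldehyde | O=Cc1ccc(O)cc1 | starting material
2 | geranyl bromide, (2E)-1-bromo-3,7-dimethylocta-2,6-diene | CC(C)=CCC/C(C)=C/CBr | starting material
3 | 4-{[(2E)-3,7-dimethylocta-2,6-dien-1-yl]oxy}benzaldehyde | CC(C)=CCC/C(C)=C/COc1ccc(C=O)cc1 | intermediate
4 | (E)-4-methoxybut-3-en-2-one | CO/C=C/C(C)=O | starting material
5 | thiophenol | Sc1ccccc1 | starting material
6 | benzenesulfenyl chloride | ClSc1ccccc1 | intermediate
7 | 4-chloro-4-methoxy-3-(phenylsulfanyl)butan-2-one (racemic, diastereomer mixture) | COC(Cl)C(Sc1ccccc1)C(C)=O | intermediate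
8 | 4-methoxy-3-(phenylsulfanyl)but-3-en-2-one (E/Z mixture) | COC=C(Sc1ccccc1)C(C)=O | intermediate
9 | 1-methoxy-2-(phenylsulfanyl)-3-(trimethylsilyloxy)buta-1,3-diene (E/Z mixture) | COC=C(Sc1ccccc1)C(=C)O[Si](C)(C)C | intermediate
10 | (5S)-5-(4-{[(2E)-3,7-dimethylocta-2,6-dien-1-yl]oxy}phenyl)-1-methoxy-2-(phenylsulfanyl)-5-(trimethylsilyloxy)pent-1-en-3-one | CC(C)=CCC/C(C)=C/COc1ccc([C@H](CC(=O)C(Sc2ccccc2)=COC)O[Si](C)(C)C)cc1 | intermediate
11 | (2S)-2-(4-{[(2E)-3,7-dimethylocta-2,6-dien-1-yl]oxy}phenyl)-5-(phenylsulfanyl)-2,3-dihydro-4H-pyran-4-one | CC(C)=CCC/C(C)=C/COc1ccc([C@@H]2CC(=O)C(Sc3ccccc3)=CO2)cc1 | intermediate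
12 | (2S)-2-(4-{[(2E)-3,7-dimethylocta-2,6-dien-1-yl]oxy}phenyl)-5-(phenylsulfinyl)-2,3-dihydro-4H-pyran-4-one (both configurations at sulfur) | CC(C)=CCC/C(C)=C/COc1ccc([C@@H]2CC(=O)C(S(=O)c3ccccc3)=CO2)cc1 | intermediate
13 | methyl acetoacetate | COC(=O)CC(C)=O | starting material
14 | methyl 3-(trimethylsilyloxy)but-2-enoate | COC(=O)C=C(C)O[Si](C)(C)C | intermediate
15 | lithium 1-methoxy-3-(trimethylsilyloxy)buta-1,3-dien-1-olate | [Li+].COC([O-])=CC(=C)O[Si](C)(C)C | intermediate
16 | 1-methoxy-1,3-bis(trimethylsilyloxy)buta-1,3-diene | COC(O[Si](C)(C)C)=CC(=C)O[Si](C)(C)C | intermediate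
17 | (2S)-2-(4-{[(2E)-3,7-dimethylocta-2,6-dien-1-yl]oxy}phenyl)-5-methoxy-4a-(phenylsulfinyl)-5,7-bis(trimethylsilyloxy)-2,3,4a,5,8,8a-hexahydro-4H-chromen-4-one (cis-fused; mixture at C5 and sulfur) | CC(C)=CCC/C(C)=C/COc1ccc([C@@H]2CC(=O)C3(S(=O)c4ccccc4)C(OC)(O[Si](C)(C)C)C=C(O[Si](C)(C)C)CC3O2)cc1 | intermediate
18 | (2S)-2-(4-{[(2E)-3,7-dimethylocta-2,6-dien-1-yl]oxy}phenyl)-5-methoxy-5,7-bis(trimethylsilyloxy)-2,3,5,8-tetrahydro-4H-chromen-4-one | CC(C)=CCC/C(C)=C/COc1ccc([C@@H]2CC(=O)C3=C(CC(O[Si](C)(C)C)=CC3(OC)O[Si](C)(C)C)O2)cc1 | intermediate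
19 | (2S)-5,7-dihydroxy-2-(4-{[(2E)-3,7-dimethylocta-2,6-dien-1-yl]oxy}phenyl)-2,3-dihydro-4H-chromen-4-one, (S)-4'-O-geranylnaringenin | CC(C)=CCC/C(C)=C/COc1ccc([C@@H]2CC(=O)c3c(O)cc(O)cc3O2)cc1 | target

**Step count.** Total: 8 steps. Longest linear sequence: 5 steps (steps 2, 3, 4, 5, 8).

**Steps most likely to fail**

1. Step 8 (proposed new method). The vinylogous-ester dienophile may add so slowly that the bis-silyloxy diene is lost first by thermal or protic decay. Silyl transfer to the sulfinyl oxygen (a Pummerer-type diversion) or capture of the released sulfenic acid by the silyl enol ether or the geranyl alkenes could also consume material. The fallback uses known chemistry, sets out from 2 and comes back at 19. Compound 2 would alkylate commercial 4-hydroxyphenylboronic acid pinacol ester (K2CO3, acetone) to 2-(4-{[(2E)-3,7-dimethylocta-2,6-dien-1-yl]oxy}phenyl)-4,4,5,5-tetramethyl-1,3,2-dioxaborolane F1, and NaIO4/NH4OAc in aqueous acetone would free (4-{[(2E)-3,7-dimethylocta-2,6-dien-1-yl]oxy}phenyl)boronic acid F2. Commercial 5,7-dihydroxychromone would be silylated (TBSOTf, 2,6-lutidine, CH2Cl2) to 5,7-bis(tert-butyldimethylsilyloxy)-4H-chromen-4-one F3. Palladium(II)/pyridine-oxazoline-catalysed asymmetric conjugate addition of F2 to F3 (Pd(OCOCF3)2, the t-BuPyOx enantiomer that gives the 2S adduct, NH4PF6, H2O, ClCH2CH2Cl, 60 °C) should give (2S)-5,7-bis(tert-butyldimethylsilyloxy)-2-(4-{[(2E)-3,7-dimethylocta-2,6-dien-1-yl]oxy}phenyl)-2,3-dihydro-4H-chromen-4-one F4. KHF2 in MeOH at rt would then free both phenols to give 19 without base.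

2. Step 4. Facial selectivity may be poor with the sulfur-substituted diene, or the geranyl ether may be lost during the acid-induced ring closure. The fallback sets out from 3 and comes back at 11; it brings sulfur in after the ring is made. Commercial (E)-1-methoxy-3-(trimethylsilyloxy)buta-1,3-diene would be used under the same BINOL–titanium catalysis, for which aryl aldehydes are the standard case, to give (5S)-5-(4-{[(2E)-3,7-dimethylocta-2,6-dien-1-yl]oxy}phenyl)-1-methoxy-5-(trimethylsilyloxy)pent-1-en-3-one F5. Ring closure with PPTS or catalytic TFA would give (2S)-2-(4-{[(2E)-3,7-dimethylocta-2,6-dien-1-yl]oxy}phenyl)-2,3-dihydro-4H-pyran-4-one F6. α-Iodination (I2, pyridine, CH2Cl2, 0 °C → rt) would give (2S)-2-(4-{[(2E)-3,7-dimethylocta-2,6-dien-1-yl]oxy}phenyl)-5-iodo-2,3-dihydro-4H-pyran-4-one F7. Palladium-catalysed C–S coupling with 5 (Pd2(dba)3, Xantphos, iPr2NEt, dioxane, not above 80 °C to avoid base-induced ring opening at C2) would return 11.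

3. Step 5. Oxygen transfer to the electron-poor vinyl sulfide may be slow, so that over-oxidation to the sulfone or attack on the trisubstituted alkenes competes. The fallback sets out from 8 and comes back at 12; it moves the oxidation ahead of the point where the geranyl chain enters. Compound 8 would be oxidised with mCPBA (CH2Cl2, −78 °C) to 4-methoxy-3-(phenylsulfinyl)but-3-en-2-one F8. LiHMDS with TMSCl present as internal quench (THF, −78 °C) would give 1-methoxy-2-(phenylsulfinyl)-3-(trimethylsilyloxy)buta-1,3-diene F9. Aldol addition to 3 under (S)-BINOL–titanium, at higher loading if the sulfoxide binds titanium, would give (5S)-5-(4-{[(2E)-3,7-dimethylocta-2,6-dien-1-yl]oxy}phenyl)-1-methoxy-2-(phenylsulfinyl)-5-(trimethylsilyloxy)pent-1-en-3-one F10, and catalytic TFA would close it to 12.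

**Further compounds**

F1 | step 8 | 2-(4-{[(2E)-3,7-dimethylocta-2,6-dien-1-yl]oxy}phenyl)-4,4,5,5-tetramethyl-1,3,2-dioxaborolane | CC(C)=CCC/C(C)=C/COc1ccc(B2OC(C)(C)C(C)(C)O2)cc1
F2 | step 8 | (4-{[(2E)-3,7-dimethylocta-2,6-dien-1-yl]oxy}phenyl)boronic acid | CC(C)=CCC/C(C)=C/COc1ccc(B(O)O)cc1
F3 | step 8 | 5,7-bis(tert-butyldimethylsilyloxy)-4H-chromen-4-one | O=c1ccoc2cc(O[Si](C)(C)C(C)(C)C)cc(O[Si](C)(C)C(C)(C)C)c12
F4 | step 8 | (2S)-5,7-bis(tert-butyldimethylsilyloxy)-2-(4-{[(2E)-3,7-dimethylocta-2,6-dien-1-yl]oxy}phenyl)-2,3-dihydro-4H-chromen-4-one | CC(C)=CCC/C(C)=C/COc1ccc([C@@H]2CC(=O)c3c(O[Si](C)(C)C(C)(C)C)cc(O[Si](C)(C)C(C)(C)C)cc3O2)cc1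
F5 | step 4 | (5S)-5-(4-{[(2E)-3,7-dimethylocta-2,6-dien-1-yl]oxy}phenyl)-1-methoxy-5-(trimethylsilyloxy)pent-1-en-3-one | CC(C)=CCC/C(C)=C/COc1ccc([C@H](CC(=O)/C=C/OC)O[Si](C)(C)C)cc1
F6 | step 4 | (2S)-2-(4-{[(2E)-3,7-dimethylocta-2,6-dien-1-yl]oxy}phenyl)-2,3-dihydro-4H-pyran-4-one | CC(C)=CCC/C(C)=C/COc1ccc([C@@H]2CC(=O)C=CO2)cc1
F7 | step 4 | (2S)-2-(4-{[(2E)-3,7-dimethylocta-2,6-dien-1-yl]oxy}phenyl)-5-iodo-2,3-dihydro-4H-pyran-4-one | CC(C)=CCC/C(C)=C/COc1ccc([C@@H]2CC(=O)C(I)=CO2)cc1
F8 | step 5 | 4-methoxy-3-(phenylsulfinyl)but-3-en-2-one | COC=C(C(C)=O)S(=O)c1ccccc1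
F9 | step 5 | 1-methoxy-2-(phenylsulfinyl)-3-(trimethylsilyloxy)buta-1,3-diene | COC=C(C(=C)O[Si](C)(C)C)S(=O)c1ccccc1
F10 | step 5 | (5S)-5-(4-{[(2E)-3,7-dimethylocta-2,6-dien-1-yl]oxy}phenyl)-1-methoxy-2-(phenylsulfinyl)-5-(trimethylsilyloxy)pent-1-en-3-one | CC(C)=CCC/C(C)=C/COc1ccc([C@H](CC(=O)C(=COC)S(=O)c2ccccc2)O[Si](C)(C)C)cc1
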